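Take the first readings of the midnight run: at 1.04 d, isomer of the product A stands at 2.8% of the charge and target at 7.9%. Their ratio, multiplied by that time, gives 2.93 d. This is the target lifetime, the fraction of target standing divided by the fraction of isomer of the product A made per day, a pseudo-first-order lifetime. The noon run, with the same precatalyst charge, reads 2.68 d.

| setting | midnight | noon | summer | flask |
|---|---|---|---|---|
| substrate | 0.35 M | 0.55 M | 0.25 M | 0.25 M |
| precatalyst | 8.2 mM | 8.2 mM | 16 mM | 8.2 mM |
| remark | run made earlier | run made earlier | run made earlier |  |
| time |  |  |  | 15 d |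

| run | time / d | isomer of the product A / % | target / % |
|---|---|---|---|
| midnight | 1.04 | 2.8 | 7.9 |
| midnight | 1.67 | 3.2 | 7.5 |
| midnight | 2.50 | 3.9 | 7.1 |
| midnight | 4.00 | 4.6 | 7.3 |
| midnight | 8.00 | 5.9 | 7.3 |
| midnight | 12.0 | 7.6 | 7.9 |
| noon | 0.833 | 2.3 | 7.4 |
| noon | 2.50 | 3.8 | 7.4 |
| noon | 4.00 | 4.8 | 7.3 |
| noon | 6.00 | 5.5 | 7.5 |
| noon | 10.0 | 6.8 | 7.6 |
| noon | 12.0 | 7.9 | 7.3 |
| summer | 2.50 | 5.1 | 7.8 |
| summer | 5.00 | 5.9 | 7.6 |
| summer | 8.00 | 7.4 | 7.1 |
| summer | 10.0 | 8.2 | 7.0 |
| summer | 12.0 | 8.6 | 7.3 |

(readings scatter by 0.3 percentage points)

- the numbers in the tables scatter with a standard deviation of 0.3 percentage points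
- a reading or a percentage of target counts all its forms, free or not

1. share of isomer of the product A in isomer of the product A plus target at 80 min
2. share of isomer of the product A in isomer of the product A plus target at 15 d

The forecast and I dispute the early share in the flask. I hold that target feeds isomer of the product A, and I count 80 min against the lifetime of the first readings, as a rough figure: the noon run's first reading, at 0.833 d, comes later than 80 min, so target at 80 min is unread. So 80 min is 0.0189 of a lifetime, and I expect a share of 1.86%. The forecast sees a burst of isomer of the product A relaxing over about 0.8 d, followed by a straight line. It adds “Target is unobserved this early” and gives 8% at 80 min and 54% at 15 d. Its early share is higher than mine by a factor of 4.30. I set no number against its late one.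

The flask gives 2.42% at 80 min and 53.7% at 15 d.

    substrate + catalyst ⇌ target + catalyst, rate k1*[substrate]*[catalyst] forward; the back reaction follows from the equilibrium constant (K = 0.0960, k = 5.72 L mol⁻¹ h⁻¹)
    target + catalyst ⇌ isomer of the product A + catalyst, rate k2*[catalyst]*[target] forward; the back reaction follows from the equilibrium constant (K = 4.30, k = 7.89 L mol⁻¹ h⁻¹)
    isomer of the product A + catalyst ⇌ isomer of the product B + catalyst, rate k3*[catalyst]*[isomer of the product A] forward; the back reaction follows from the equilibrium constant (K = 1.20, k = 3.05 L mol⁻¹ h⁻¹)
    crystals ⇌ target, rate k4*(cs4 - [target]) while solid is left; crystals form when [target] > cs4 (solubility = 0.160 M, k = 4.42 h⁻¹)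
    precatalyst → catalyst (k = 1.59 h⁻¹)
    2 catalyst ⇌ resting dimer (K = 18000 L mol⁻¹, k = 17.4 L mol⁻¹ h⁻¹)

The early share falls nearer my figure, while the forecast's burst and line stands at 15 d, its region. At 0.450 d the flask holds 7.37% of target. The same reckoning as for 2.93 d, time multiplied by target over isomer of the product A, gives 2.24 d on the flask's early share; this is a figure of that moment, not a lifetime of the flask. Stretched by the ratio of precatalyst charges for the neighbour flask with 0.0020 M, it becomes 9.19 d, which predicts a share of 0.601% at 80 min. That neighbour flask gives 0.609%.

The data were generated by integration with constants of no real substance; scatter was added.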